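The readings come from a simulation from invented constants; scatter was added.

Begin at early times: c(target) climbs in both earlier runs, and the highest readings stand at 29.9% in birch and 42.2% in elm, both at 0.625 d.

common to all: substrate 0.10 M; precatalyst 10 mol%
- birch: partner 1.3 equiv (in portions, 2); run made earlier; portions every 8.0 h
- elm: partner 2 equiv (in portions, 2); run made earlier; portions every 8.0 h
- flask: partner 0.900 equiv (in portions, 2); the portions of partner follow each other after 8.0 h, the first at the start; time 3.0 d

| run | time / d | target / % | substrate / % |
|---|---|---|---|
| birch | 0.208 | 10.5 | 89.2 |
| birch | 0.625 | 29.9 | 70.8 |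
| birch | 1.04 | 27.0 | 72.7 |
| birch | 1.67 | 18.4 | 81.9 |
| birch | 2.50 | 11.1 | 90.6 |
| birch | 3.00 | 7.1 | 92.4 |
| elm | 0.250 | 21.5 | 80.6 |
| elm | 0.417 | 34.0 | 66.7 |
| elm | 0.625 | 42.2 | 56.6 |
| elm | 1.04 | 37.2 | 61.3 |
| elm | 1.67 | 25.6 | 74.1 |
| elm | 3.00 | 10.2 | 87.3 |

(each reading ± 1 percentage point)

- the numbers in the tables scatter by 1 percentage point (one standard deviation)
- the reaction counts as stopped when no species that holds the substrate changes by six tenths of a point or more over the second half of the time

* at 3.0 d, what has stopped the reaction, if anything has (the partner has run out first / it is still moving / all of the substrate has reacted / forward and back rates have come level)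
* target at 3.0 d, in percent of the substrate charged

Rank the time scales from the fastest. The portions come first: they are 8.0 h apart, sooner than the highest readings, so birch and elm have both portions in them while target is still rising. The fall comes next. In elm, c(target) drops from 37.2% at 1.04 d to 10.2% at 3.00 d, while c(substrate) recovers from 61.3% to 87.3%, so read this as target going back to substrate.

Take first-order fall constants from two readings of target in each run, those at 1.04 d and 3.00 d: 0.682 d⁻¹ in birch and 0.660 d⁻¹ in elm, mean 0.671 d⁻¹. Count in the halving time of target, the time in which c(target) falls to half on the late branch: 1.03 d. The asked time lies 1.90 halvings beyond 1.04 d.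

For the dose, compare the two readings at 3.00 d: they scale with an exponent of 0.841, which puts this flask at 5.21%. On the same halving time, that target loses 9 percentage points over the second half, far beyond the stopping margin, so this reckoning calls the flask still moving.

The forecast says it is still moving and 5.5%, somewhat above this reckoning, with the smoothed values “scaling roughly as dose^0.8”.

The flask gives it is still moving and 5.55%.

    substrate + partner + catalyst ⇌ target + catalyst, rate k1*[substrate]*[partner]*[catalyst] forward; the back reaction follows from the equilibrium constant (K = 15.0 M⁻¹, k = 1.60 M⁻² min⁻¹)
    partner + precatalyst → catalyst + spent reagent (k = 0.280 M⁻¹ min⁻¹)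
    substrate → decomposition product (k = 4.80 × 10⁻⁷ min⁻¹)
    partner → decomposed reagent (k = 0.00150 min⁻¹)

Count halvings of 1.03 d from the 14.3% of target that the flask holds at 1.50 d: they give 5.21% at 3.0 d, against 5.55%, and 12.8% for the same flask read at 40 h, against 12.9%. In this flask the decomposition of partner has a half-life of 0.321 d, shorter than the 0.38 d of the forward step to target alone at 0.589 d. At 3.00 d decomposed reagent stands at 0.0721 M, and 2.6% of the charged partner is left.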